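## Structural features

The target is a drimane-type sesquiterpene hydroquinone. It has a trans-fused decalin (ring A: C1–C5 and C10, with the gem-dimethyl group at C4; ring B: C5–C10) whose C9 is joined through an exocyclic, fully substituted double bond to C11. C11 carries chlorine and a 2,5-dihydroxy-3-methoxyphenyl ring. There are three stereocentres, all S: the adjacent ring-fusion pair C5 (CH) and C10 (quaternary, angular methyl), and C8 (CH–CH3). C8 and C10 both flank the sp2 carbon C9, so their methyl groups stand 1,3-syn and the C8 methyl is axial. The alkene is E: chlorine lies on the C8 side and the aryl ring on the side of quaternary C10, where it must twist out of the alkene plane. Fragile groups are the free hydroquinone (air oxidation to the quinone) and the electron-rich styrenyl chloride (acid); on the way, the exocyclic methylene (acid isomerisation) and the α-methyl aldehyde (base epimerisation) also need care. The real difficulty is the congested tetrasubstituted chloroalkene of defined geometry next to a quaternary centre, together with absolute control of C5 and C8, which lie far apart with no functional group between them. The key step exploits the fact that C9 is the common neighbour of C8, C10 and C11. If C9≡C11 is an aryl alkyne held on a chain from C5, a radical at C10 can close ring B at C9 and leave a linear radical at C11. The two in-plane flanks of that radical differ strongly (equatorial hydrogen at C8 against the C1 methylene at C10), so the C10 configuration and the chlorine geometry should come from one event.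

## Logic of the disconnections

**20 to 19.** The two O–Si bonds are cut. The phenolic oxygens must stay masked while trivalent iron and radicals are present, and silyl ethers can be removed at the very end by buffered fluoride, which leaves the vinyl chloride alone. The demand is exclusion of air in the last step.

**19 to 18.** The bonds C9–C10 and C11–Cl are cut, together with one C–H bond of the C10 methyl. This removes ring B, the C10 stereocentre and the alkene geometry at once and leaves a monocyclic enyne that holds only C5 and C8. The forward step must add a hydrogen atom to the exocyclic methylene only, close 6-exo onto the alkyne before the C10 radical is intercepted, fuse the rings trans, and deliver chlorine to C11 from the C8 side. The silyl groups of 18 are kept on purpose: a free ortho phenol would be oxidised by iron or would add to the alkyne.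

**18 to 13 and 17.** The sp–sp2 bond between C11 and the arene is cut. This separates the whole terpenoid part from the arene and allows a convergent coupling under mild conditions. The demand is that a hindered ortho-silyloxy aryl iodide couples without loss of silyl groups.

**17 to 16 to 14 (through 15).** The O–Si bonds are cut, then an aryl C–O bond is traced back to an aryl C–CHO bond. All four arene substituents, with iodine already ortho to the hydroxyl, then come from one cheap commercial compound. The demand is that the electron-rich diol 16 is handled without air and silylated at once.

**13 to 12 to 11.** The C9≡C11 triple bond is reduced to a one-carbon homologation of an aldehyde, and the aldehyde to a primary alcohol. The demand is that C8, which is α to the carbonyl in 12, does not epimerise.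

**11 to 7 and 8 (through 9 and 10).** The sp3–sp3 bond C6–C7 is cut, midway between the two stereocentres. Each centre then comes from its own enantiopure piece: C8 from commercial 8 and C5 from 7. Because 8 is used as its alkoxide 10, no protecting group is needed, and the cut saves several steps compared with carrying an arene-bearing alkyne into the coupling. The demand is a copper-catalysed coupling of two β-branched partners and a homoallylic organomagnesium 9 that keeps its structure.

**7 to 6 to 5 to 4 to 2 (through 3) to 1.** In turn: the C–Br bond; the resolution that supplies C5; the reduction of the carboxyl carbon; the shift of the ring double bond of 2 to the exocyclic position, which creates the C5–H bond; and the oxidation of the aldehyde. The demands are kinetic deprotonation at the methyl group cis to the carboxylate with protonation at the α-carbon, and sufficient enantiodiscrimination in 5.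

## Other disconnections considered

**Alternative 1:** The cut goes through C4–C5 and C9–C10, with a C8–O bond to the phenol added as a temporary third bond. It leads back to the achiral farnesylated phenol A1. In the forward direction a chiral Brønsted acid, made from SnCl4 and a binaphthol monoether, would protonate the terminal double bond of A1. A chair–chair cascade would then close rings A and B and be ended by the phenol oxygen at C8, giving the trans-fused chromane A2.

- In its favour: this is an established class of enantioselective polyene cyclisation. It would form two carbocycles and four stereocentres from a substrate without a stereocentre, and it needs no resolution. On precedent, on the number of rings and centres formed in one step, and on absolute control by a catalyst, it is better than the chosen plan.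
- Against it here: A2 has oxygen at C8, hydrogen at C9 and a CH2 group at C11. The target needs hydrogen at C8 with the methyl axial, a C9=C11 double bond and chlorine at C11. The C8–O bond would have to be broken, C8 reduced with control of configuration, C11 raised by two oxidation levels and chlorinated, and the alkene geometry set by a later, unrelated step.
- Comparison: mechanistically the cationic cascade is more secure than the radical cascade. Structurally it solves the decalin, which is the easier part, and leaves the chloroalkene open. In step economy a short way to A2 would be followed by a long and uncertain sequence, against one step after the key step in the chosen plan.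

**Alternative 2:** The cut goes through C1–C10 and C4–C5. Ring B is taken from 2,6-dimethylbenzoquinone A3 and ring A from 4-methylpenta-1,3-diene A4. In the forward direction a chiral oxazaborolidinium ion (the B-o-tolyl oxazaborolidine of α,α-diphenylprolinol activated by HNTf2) would direct A4 onto one methyl-bearing double bond of A3. The product would be the cis-fused ene-dione A5 with quaternary C10 set by the catalyst.

- In its favour: both partners are simple and achiral, the quaternary centre is made by a well-studied catalytic reaction, and the C9 carbonyl is a handle for attaching C11. On absolute stereocontrol without resolution and on precedent it is better than the chosen plan.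
- Against it here: A4 is a reluctant diene, because the terminal gem-dimethyl group disfavours the s-cis conformer, and it is prone to cationic oligomerisation under a strong Lewis acid. The C4–C5 bond must form at that hindered terminus. A5 is cis-fused and would have to be epimerised at C5. The C6 carbonyl and two ring double bonds would have to be removed and C8 set by a reduction. The C9 ketone, flanked by C10 and C8, would then have to become the tetrasubstituted chloro(aryl)alkene, for which no geometry-controlled method is at hand.
- Comparison: structurally the alternative builds C10 well but leaves C5, C8 and the alkene for later. Mechanistically its key step is the safer one. In step economy the chosen plan is clearly shorter after the key step and is the only one of the two that addresses the alkene geometry.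

**Alternative 3:** The cut goes through C5–C10 and C8–C9 and leads back to the acyclic allene–diene A6, an axially chiral aryl(chloro)allene tethered through C1–C4 to an (E,E)-diene. On heating, the tether-proximal C9=C10 bond of A6 would add to the diene. The diene should approach the face on which the C11 chlorine lies, away from the aryl group, so that chlorine ends cis to C8. The (E,E)-diene places C4 and the C8 methyl cis, and the axis is translated into C10. The product would be the 6,7-didehydro bis-pivalate A7.

- In its favour: both rings, three stereocentres and the alkene geometry would arise in one reagent-free step. A7 would be only a diimide reduction of the disubstituted C6=C7 bond and an ester cleavage away from the target. On bonds and stereocentres formed in the key step it is better than the chosen plan, and on steps after the key step it is nearly equal.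
- Against it here: A6 is needed as a single axial enantiomer. It is a tetrasubstituted chloroallene whose asymmetric preparation is doubtful, as is its configurational stability at the temperature of cycloaddition. The reacting termini are a neopentyl-type diene carbon (C5) and a fully substituted dienophile carbon (C10). The cis/trans fusion preference in cyclisations of this tether length is often weak, and the distal allene bond could compete.
- Comparison: both plans rest on a step without direct precedent, and both derive the alkene geometry from approach to a linear C9–C11 unit. The chosen plan secures C5 and C8 beforehand by conventional means and asks its key step for one stereocentre. The alternative stakes three centres on one stereogenic axis that is hard to obtain, and its precursor synthesis would be longer.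

Key step: step 12

Assumption 1: the target is specified without an axial descriptor, so rotation about the C11–aryl bond is taken as free at room temperature in the hydroquinone; slowly interconverting rotamers of silyl ether 19 would converge on desilylation.

Assumption 2: the lipase in step 4 is taken to acetylate the (R)-alcohol faster, as the empirical size model for primary alcohols predicts; if the preference were the reverse, the acetylated fraction would be carried on after methanolysis, at the cost of one step.

## Route

Step 1
Reactants: 1 β-cyclocitral (2,6,6-trimethylcyclohex-1-ene-1-carbaldehyde)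
Product: 2 β-cyclogeranic acid (2,6,6-trimethylcyclohex-1-ene-1-carboxylic acid)
Conditions: NaClO2, NaH2PO4, 2-methyl-2-butene, t-BuOH/H2O, rt
Reagents that add atoms: sodium chlorite, [Na+].[O-]Cl=O
Why: Pinnick (chlorite) oxidation is the standard way to take a hindered conjugated aldehyde to the acid; the hypochlorite scavenger protects the tetrasubstituted alkene, and no stereocentre is involved.

Step 2
Reactants: 2 β-cyclogeranic acid
Product: 4 (±)-γ-cyclogeranic acid (rac-2,2-dimethyl-6-methylidenecyclohexane-1-carboxylic acid), via dilithium dienediolate 3 (not isolated)
Conditions: LiN(iPr)2 (2.3 equiv), THF, −78 to 0 °C; then AcOH, −78 °C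
Reagents that add atoms: none
Why: Deconjugative protonation through the acid dianion: the lithium carboxylate directs the amide base to the allylic methyl cis to it, and kinetic protonation of dienediolate 3 at the α-carbon moves the double bond to the exocyclic position; C5 is formed racemic here.

Step 3
Reactants: 4 (±)-γ-cyclogeranic acid
Product: 5 (±)-γ-cyclogeraniol (rac-(2,2-dimethyl-6-methylidenecyclohexyl)methanol)
Conditions: LiAlH4, THF, 0 °C to reflux; aqueous NaOH work-up
Reagents that add atoms: none
Why: Hydride reduction of a carboxylic acid to the primary alcohol; the isolated 1,1-disubstituted alkene is inert to LiAlH4.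

Step 4
Reactants: 5 (±)-γ-cyclogeraniol
Product: 6 (S)-γ-cyclogeraniol, [(1S)-2,2-dimethyl-6-methylidenecyclohexyl]methanol
Conditions: Burkholderia cepacia lipase (immobilised), vinyl acetate, t-BuOMe, rt, to just past half conversion; chromatography
Reagents that add atoms: none
Why: Lipase-catalysed kinetic resolution by irreversible transesterification: the enzyme should acetylate the (R)-alcohol faster, and running past half conversion raises the enantiopurity of the recovered (S)-alcohol; this step fixes C5 for the whole route.

Step 5
Reactants: 6 (S)-γ-cyclogeraniol
Product: 7 (2S)-2-(bromomethyl)-1,1-dimethyl-3-methylidenecyclohexane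
Conditions: CBr4, PPh3, CH2Cl2, 0 °C to rt
Reagents that add atoms: carbon tetrabromide, BrC(Br)(Br)Br
Why: Appel bromination replaces the primary hydroxyl by SN2 at the CH2 group under neutral conditions, so the adjacent stereocentre and the exocyclic alkene are untouched.

Step 6
Reactants: 7 (2S)-2-(bromomethyl)-1,1-dimethyl-3-methylidenecyclohexane; 8 (R)-3-bromo-2-methylpropan-1-ol
Product: 11 (2S)-4-[(1S)-2,2-dimethyl-6-methylidenecyclohexyl]-2-methylbutan-1-ol, via cyclohexylmethylmagnesium bromide 9 (not isolated), via chloromagnesium alkoxide 10 (not isolated)
Conditions: 7, Mg, THF, 40 °C; 8, MeMgCl (1.0 equiv), THF, −40 °C; combine with Li2CuCl4 (cat.), NMP, THF, −20 °C to rt; aq. NH4Cl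
Reagents that add atoms: none
Why: Copper-catalysed sp3–sp3 cross-coupling of a Grignard reagent with a primary bromide; the hydroxyl of 8 is masked in the flask as its magnesium alkoxide, so no protecting group is needed, and the bond forms between two CH2 carbons, so C5 and C8 are carried over unchanged.

Step 7
Reactants: 11 (2S)-4-[(1S)-2,2-dimethyl-6-methylidenecyclohexyl]-2-methylbutan-1-ol
Product: 12 (2S)-4-[(1S)-2,2-dimethyl-6-methylidenecyclohexyl]-2-methylbutanal
Conditions: Dess–Martin periodinane, CH2Cl2, 0 °C to rt
Reagents that add atoms: none
Why: Dess–Martin oxidation stops at the aldehyde under non-enolising conditions, which protects the α-stereocentre C8; the alkene is inert to the iodinane.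

Step 8
Reactants: 12 (2S)-4-[(1S)-2,2-dimethyl-6-methylidenecyclohexyl]-2-methylbutanal
Product: 13 (2S)-1,1-dimethyl-3-methylidene-2-[(3S)-3-methylpent-4-yn-1-yl]cyclohexane
Conditions: dimethyl (1-diazo-2-oxopropyl)phosphonate, K2CO3, MeOH, 0 °C to rt
Reagents that add atoms: dimethyl (1-diazo-2-oxopropyl)phosphonate, COP(=O)(OC)C(=[N+]=[N-])C(C)=O
Why: The Ohira–Bestmann variant of the Seyferth–Gilbert homologation turns the aldehyde into the terminal alkyne with one added carbon (C11); under cold carbonate conditions an α-alkyl aldehyde without a β-heteroatom is expected to keep its configuration.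

Step 9
Reactants: 14 5-iodovanillin (4-hydroxy-3-iodo-5-methoxybenzaldehyde)
Product: 16 2-iodo-6-methoxybenzene-1,4-diol, via aryl formate 15 (not isolated)
Conditions: H2O2 (30 % aq.), NaOH, THF/H2O, 0 °C to rt, Ar; then aq. HCl, Na2S2O4 wash
Reagents that add atoms: hydrogen peroxide, OO
Why: Dakin oxidation: the para-phenoxide drives aryl migration in the peroxide adduct and the formate is hydrolysed in the same pot; the aryl iodide is inert to alkaline peroxide.

Step 10
Reactants: 16 2-iodo-6-methoxybenzene-1,4-diol
Product: 17 1,4-bis(tert-butyldimethylsilyloxy)-2-iodo-6-methoxybenzene
Conditions: TBSCl, imidazole, DMF, rt to 40 °C, Ar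
Reagents that add atoms: tert-butyldimethylsilyl chloride, CC(C)(C)[Si](C)(C)Cl
Why: Standard silyl ether formation on both phenols, with gentle warming for the hydroxyl flanked by iodine and methoxy; it masks the oxidation-prone hydroquinone for the metal-mediated steps.

Step 11
Reactants: 13 (2S)-1,1-dimethyl-3-methylidene-2-[(3S)-3-methylpent-4-yn-1-yl]cyclohexane; 17 1,4-bis(tert-butyldimethylsilyloxy)-2-iodo-6-methoxybenzene
Product: 18 1,4-bis(tert-butyldimethylsilyloxy)-2-{(3S)-5-[(1S)-2,2-dimethyl-6-methylidenecyclohexyl]-3-methylpent-1-yn-1-yl}-6-methoxybenzene
Conditions: Pd(PPh3)2Cl2 (cat.), CuI (cat.), Et3N/THF, degassed, rt to 40 °C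
Reagents that add atoms: none
Why: Sonogashira coupling of an aryl iodide with a terminal alkyne runs near room temperature, where aryl silyl ethers, the exocyclic alkene and the propargylic stereocentre are stable; the silyl group on the ortho oxygen also prevents closure to a benzofuran.

Step 12
Reactants: 18 1,4-bis(tert-butyldimethylsilyloxy)-2-{(3S)-5-[(1S)-2,2-dimethyl-6-methylidenecyclohexyl]-3-methylpent-1-yn-1-yl}-6-methoxybenzene
Product: 19 1,4-bis(tert-butyldimethylsilyloxy)-2-{(E)-chloro[(2S,4aS,8aS)-2,5,5,8a-tetramethyloctahydronaphthalen-1(2H)-ylidene]methyl}-6-methoxybenzene
Conditions: Fe(acac)3, PhSiH3, TsCl (added in portions), i-PrOH/PhCF3 (1:5), high dilution, Ar, 0 °C to rt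
Reagents that add atoms: 4-methylbenzenesulfonyl chloride, Cc1ccc(cc1)S(=O)(=O)Cl
Why: Proposed new method: an iron hydride formed from Fe(acac)3 and the alkoxysilane made from PhSiH3 and i-PrOH transfers a hydrogen atom to the CH2 terminus of the 1,1-disubstituted alkene, which creates the C10 methyl and a tertiary C10 radical; this radical adds 6-exo-dig to C9 of the aryl alkyne (ring B, bond C9–C10), the regiochemistry that places the new radical at C11 in conjugation with the arene, and the linear α-aryl vinyl radical then abstracts chlorine from TsCl, the sulfonyl radical being reduced to sulfinate by divalent iron, which returns trivalent iron. The closest known reaction types are Fe(acac)3/PhSiH3 hydrogen-atom-transfer radical cyclisations of alkenes onto π-acceptors and the radical Markovnikov hydrochlorination of alkenes with TsCl; they have not been joined through an alkyne. C10 (S) is set in a chair-like transition state in which the C5–C6 bond and the forming C9–C10 bond are both equatorial on ring A, so the methyl turns axial and the fusion is trans; the preset C5 centre decides which face this is, and the C8 methyl is axial in that chair, a contact kept small by the long forming bond and the linear alkyne. The alkene geometry is set at chlorine transfer: the aryl ring of the vinyl radical stands perpendicular to the alkene plane, TsCl must approach within that plane, and the C10 flank is shielded by the C1 methylene while the C8 flank shows only an equatorial hydrogen, so chlorine should end cis to C8 (E). The step needs ring closure to outrun chlorine capture at C10 (served by dilution and portionwise TsCl), chlorine transfer to outrun hydrogen abstraction by the vinyl radical (served by the weak S–Cl bond and a solvent poor in weak C–H bonds), and hydrogen-atom transfer to the alkene in preference to the alkyne (inherent in the reagent). The silyl ethers keep the hydroquinone from oxidation by trivalent iron and keep the ortho oxygen off the alkyne.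

Step 13
Reactants: 19 1,4-bis(tert-butyldimethylsilyloxy)-2-{(E)-chloro[(2S,4aS,8aS)-2,5,5,8a-tetramethyloctahydronaphthalen-1(2H)-ylidene]methyl}-6-methoxybenzene
Product: 20 2-{(E)-chloro[(2S,4aS,8aS)-2,5,5,8a-tetramethyloctahydronaphthalen-1(2H)-ylidene]methyl}-6-methoxybenzene-1,4-diol (CNP0162917.1)
Conditions: Bu4NF, AcOH, THF (degassed), 0 °C, Ar
Reagents that add atoms: none
Why: Fluoride desilylation cleaves aryl silyl ethers rapidly; acetic acid keeps the phenols protonated so that, with air excluded, the hydroquinone is not oxidised, and the vinyl chloride and the stereocentres are not affected.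

## Compound list

1 | β-cyclocitral (2,6,6-trimethylcyclohex-1-ene-1-carbaldehyde) | CC1=C(C=O)C(C)(C)CCC1 | starting material
2 | β-cyclogeranic acid (2,6,6-trimethylcyclohex-1-ene-1-carboxylic acid) | CC1=C(C(=O)O)C(C)(C)CCC1 | intermediate
3 | dilithium (2,2-dimethyl-6-methylidenecyclohexylidene)methanediolate | [Li+].[Li+].[O-]C([O-])=C1C(=C)CCCC1(C)C | intermediate
4 | (±)-γ-cyclogeranic acid (rac-2,2-dimethyl-6-methylidenecyclohexane-1-carboxylic acid) | OC(=O)C1C(C)(C)CCCC1=C | intermediate
5 | (±)-γ-cyclogeraniol (rac-(2,2-dimethyl-6-methylidenecyclohexyl)methanol) | OCC1C(C)(C)CCCC1=C | intermediate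
6 | [(1S)-2,2-dimethyl-6-methylidenecyclohexyl]methanol | OC[C@H]1C(C)(C)CCCC1=C | intermediate
7 | (2S)-2-(bromomethyl)-1,1-dimethyl-3-methylidenecyclohexane | BrC[C@H]1C(C)(C)CCCC1=C | intermediate
8 | (R)-3-bromo-2-methylpropan-1-ol | OC[C@@H](C)CBr | starting material
9 | {[(1S)-2,2-dimethyl-6-methylidenecyclohexyl]methyl}magnesium bromide | Br[Mg]C[C@H]1C(C)(C)CCCC1=C | intermediate
10 | chloromagnesium (R)-3-bromo-2-methylpropan-1-olate | Cl[Mg]OC[C@@H](C)CBr | intermediate
11 | (2S)-4-[(1S)-2,2-dimethyl-6-methylidenecyclohexyl]-2-methylbutan-1-ol | OC[C@@H](C)CC[C@H]1C(C)(C)CCCC1=C | intermediate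
12 | (2S)-4-[(1S)-2,2-dimethyl-6-methylidenecyclohexyl]-2-methylbutanal | O=C[C@@H](C)CC[C@H]1C(C)(C)CCCC1=C | intermediate
13 | (2S)-1,1-dimethyl-3-methylidene-2-[(3S)-3-methylpent-4-yn-1-yl]cyclohexane | C#C[C@@H](C)CC[C@H]1C(C)(C)CCCC1=C | intermediate
14 | 5-iodovanillin (4-hydroxy-3-iodo-5-methoxybenzaldehyde) | COc1cc(C=O)cc(I)c1O | starting material
15 | 4-hydroxy-3-iodo-5-methoxyphenyl formate | COc1cc(OC=O)cc(I)c1O | intermediate
16 | 2-iodo-6-methoxybenzene-1,4-diol | COc1cc(O)cc(I)c1O | intermediate
17 | 1,4-bis(tert-butyldimethylsilyloxy)-2-iodo-6-methoxybenzene | COc1cc(O[Si](C)(C)C(C)(C)C)cc(I)c1O[Si](C)(C)C(C)(C)C | intermediate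
18 | 1,4-bis(tert-butyldimethylsilyloxy)-2-{(3S)-5-[(1S)-2,2-dimethyl-6-methylidenecyclohexyl]-3-methylpent-1-yn-1-yl}-6-methoxybenzene | COc1cc(O[Si](C)(C)C(C)(C)C)cc(C#C[C@@H](C)CC[C@H]2C(C)(C)CCCC2=C)c1O[Si](C)(C)C(C)(C)C | intermediate
19 | 1,4-bis(tert-butyldimethylsilyloxy)-2-{(E)-chloro[(2S,4aS,8aS)-2,5,5,8a-tetramethyloctahydronaphthalen-1(2H)-ylidene]methyl}-6-methoxybenzene | COc1cc(O[Si](C)(C)C(C)(C)C)cc(/C(Cl)=C2/[C@@H](C)CC[C@H]3C(C)(C)CCC[C@]23C)c1O[Si](C)(C)C(C)(C)C | intermediate
20 | 2-{(E)-chloro[(2S,4aS,8aS)-2,5,5,8a-tetramethyloctahydronaphthalen-1(2H)-ylidene]methyl}-6-methoxybenzene-1,4-diol | COc1cc(O)cc(/C(Cl)=C2/[C@@H](C)CC[C@H]3C(C)(C)CCC[C@]23C)c1O | target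

## Step count and least certain steps

Total step count: 13. Longest linear sequence: 11 steps (steps 1–8 and 11–13); steps 9 and 10 form the two-step arene branch.

**Step 12 (key step, proposed new method).**
- What may go wrong:
  - chlorine capture by the tertiary C10 radical before ring closure, because a 6-exo closure onto an alkyne is not fast and TsCl is present throughout;
  - hydrogen capture by the vinyl radical from silane or solvent in place of chlorine;
  - closure through the cis-fused chair, because the trans chair holds the two methyls 1,3-syn;
  - back-transfer of hydrogen from the C10 radical, giving endocyclic alkene isomers, one of which would erase C5;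
  - addition of sulfonyl radicals to the alkyne.
- Fallback (known polar chemistry, from 18 back to 19): Markovnikov addition of HCl (HCl in dioxane, CH2Cl2, −20 °C) to the exocyclic alkene of 18 would give the tertiary chloride F1, which is also the expected by-product of early chlorine capture in step 12 and could be recycled the same way. Ionisation of F1 with ZnCl2·OEt2 or TiCl4 in CH2Cl2 at −78 °C would generate the C10 cation, which should attack the aryl alkyne 6-exo to give the aryl-stabilised linear vinyl cation; chloride return from the metal chloride anion on the open C8 side would give 19. This is the Lewis-acid-promoted addition of a tertiary alkyl chloride across an aryl alkyne, a cation–alkyne cyclisation ended by halide.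

**Step 2.**
- What may go wrong: incomplete or misdirected γ-deprotonation of the hindered, twisted carboxylate, leading to recovered 2 or to the endocyclic isomer.
- Fallback (from 2 back to 5): methylation of 2 (MeI, K2CO3, DMF) would give methyl β-cyclogeranate F2. Its ester dienolate (LiN(iPr)2, DMPU, THF, −78 °C) on kinetic protonation would give methyl γ-cyclogeranate F3, a compound that is also an article of commerce in perfumery. LiAlH4 would then reduce F3 to 5.

**Step 4.**
- What may go wrong: poor enantiodiscrimination, because the stereocentre is β to the hydroxyl and flanked by two fully substituted carbons.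
- Fallback (from 5 back to 6): acylation of 5 with (1S)-camphanic chloride and pyridine would give two diastereomeric esters, to be separated by crystallisation or chromatography. The camphanate of the (S)-alcohol F4, assigned by X-ray analysis, would be cleaved with K2CO3 in methanol to 6.

**Step 6.**
- What may go wrong: homocoupling while 9 is formed, ring-closing and ring-opening equilibria of the homoallylic organomagnesium, and a slow coupling of two β-branched partners.
- Fallback (from 6 and 8 back to 11, polarity reversed): 6 would be converted into the tosylate F5 (TsCl, pyridine) and 8 into the silyl ether F6 (TBSCl, imidazole). F6 with Mg would give the Grignard reagent F7. Coupling of F7 with F5 under CuCl2/1-phenylpropyne or Li2CuCl4 catalysis would give the silyl ether F8, and Bu4NF would release 11.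

**Step 8.**
- What may go wrong: epimerisation of C8 in 12 by carbonate in methanol before the aldehyde is consumed.
- Fallback (from 12 back to 13): Corey–Fuchs sequence without an enolising base at the aldehyde stage. CBr4/PPh3 in CH2Cl2 at 0 °C would give the dibromoalkene F9, and n-BuLi (2.2 equiv, THF, −78 °C) followed by water would give 13.

## Further compounds

F1 | step 12 | 1,4-bis(tert-butyldimethylsilyloxy)-2-{(3S)-5-[(1S)-2-chloro-2,6,6-trimethylcyclohexyl]-3-methylpent-1-yn-1-yl}-6-methoxybenzene (both epimers at the C–Cl carbon) | COc1cc(O[Si](C)(C)C(C)(C)C)cc(C#C[C@@H](C)CC[C@H]2C(C)(C)CCCC2(C)Cl)c1O[Si](C)(C)C(C)(C)C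
F2 | step 2 | methyl 2,6,6-trimethylcyclohex-1-ene-1-carboxylate | COC(=O)C1=C(C)CCCC1(C)C
F3 | step 2 | methyl rac-2,2-dimethyl-6-methylidenecyclohexane-1-carboxylate | COC(=O)C1C(C)(C)CCCC1=C
F4 | step 4 | [(1S)-2,2-dimethyl-6-methylidenecyclohexyl]methyl (1S,4R)-4,7,7-trimethyl-3-oxo-2-oxabicyclo[2.2.1]heptane-1-carboxylate | O=C(OC[C@H]1C(C)(C)CCCC1=C)[C@@]12CC[C@@](C)(C(=O)O1)C2(C)C
F5 | step 6 | [(1S)-2,2-dimethyl-6-methylidenecyclohexyl]methyl 4-methylbenzenesulfonate | Cc1ccc(cc1)S(=O)(=O)OC[C@H]1C(C)(C)CCCC1=C
F6 | step 6 | (R)-(3-bromo-2-methylpropoxy)(tert-butyl)dimethylsilane | CC(C)(C)[Si](C)(C)OC[C@@H](C)CBr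
F7 | step 6 | [(2R)-3-(tert-butyldimethylsilyloxy)-2-methylpropyl]magnesium bromide | CC(C)(C)[Si](C)(C)OC[C@@H](C)C[Mg]Br
F8 | step 6 | tert-butyl{(2S)-4-[(1S)-2,2-dimethyl-6-methylidenecyclohexyl]-2-methylbutoxy}dimethylsilane | CC(C)(C)[Si](C)(C)OC[C@@H](C)CC[C@H]1C(C)(C)CCCC1=C
F9 | step 8 | (2S)-2-[(3S)-5,5-dibromo-3-methylpent-4-en-1-yl]-1,1-dimethyl-3-methylidenecyclohexane | BrC(Br)=C[C@@H](C)CC[C@H]1C(C)(C)CCCC1=C
A1 | alternative 1 | 2-[(2E,6E)-3,7,11-trimethyldodeca-2,6,10-trien-1-yl]-6-methoxy-4-(pivaloyloxy)phenol | COc1cc(OC(=O)C(C)(C)C)cc(C/C=C(\C)CC/C=C(\C)CCC=C(C)C)c1O
A2 | alternative 1 | trans-fused tetracyclic chromane pivalate (drimane numbering: 5α-H, 10β-CH3, 9α-H, 8β-CH3, 8α-O–aryl; OCH3 ortho and pivaloyloxy para to the ring oxygen) | COc1cc(OC(=O)C(C)(C)C)cc2c1O[C@]1(C)CC[C@H]3C(C)(C)CCC[C@]3(C)[C@H]1C2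
A3 | alternative 2 | 2,6-dimethyl-1,4-benzoquinone | CC1=CC(=O)C=C(C)C1=O
A4 | alternative 2 | 4-methylpenta-1,3-diene | C=CC=C(C)C
A5 | alternative 2 | (4aR,8aS)-2,5,5,8a-tetramethyl-4a,5,8,8a-tetrahydronaphthalene-1,4-dione (cis-fused) | CC1=CC(=O)[C@@H]2C(C)(C)C=CC[C@]2(C)C1=O
A6 | alternative 3 | (Ra,8E,10E)-1-chloro-1-[3-methoxy-2,5-bis(pivaloyloxy)phenyl]-3,7,7-trimethyldodeca-1,2,8,10-tetraene | COc1cc(OC(=O)C(C)(C)C)cc(C(Cl)=[C@@]=C(C)CCCC(C)(C)/C=C/C=C/C)c1OC(=O)C(C)(C)C
A7 | alternative 3 | 2-{(E)-chloro[(2S,4aS,8aS)-2,5,5,8a-tetramethyl-4a,5,6,7,8,8a-hexahydronaphthalen-1(2H)-ylidene]methyl}-6-methoxy-1,4-phenylene bis(2,2-dimethylpropanoate) | COc1cc(OC(=O)C(C)(C)C)cc(/C(Cl)=C2/[C@@H](C)C=C[C@H]3C(C)(C)CCC[C@]23C)c1OC(=O)C(C)(C)C
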